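## Structural features

Sideritiflavone is a flavone: a benzene ring A is fused through C4a and C8a to a 4-pyranone ring C (O1, C2, C3, C4), and ring B, a 3,4-dihydroxyphenyl group, is attached at C2. Ring A carries no hydrogen: C5 bears a hydroxyl group hydrogen-bonded to the C4 carbonyl, and C6, C7 and C8 bear methoxy groups. There is no stereocentre, so the problem is one of regiochemistry only. The fragile groups are the catechol of ring B (oxidation, especially in base), the pyranone (opening at C2 by strong nucleophiles) and the aryl methyl ethers (strong Lewis acids). The real difficulty lies in ring A. Five neighbouring carbons (C5 to C8a) carry oxygen, the oxygen at C5 must be kept apart from the three methyl ethers and from O1, and the C4–C4a bond has to be made at a ring carbon flanked by two oxygen-bearing carbons. The key step exploits C3, the only carbon of ring C that bears just a hydrogen and sits between C2 (aryl, O1) and C4 (carbonyl). Removing C3 leaves a 2-aryl-3-oxybenzofuran, so C3 can be inserted last as a one-carbon carbene unit into the C2=C3 bond of a 2-aryl-3-siloxybenzofuran.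

## Logic of the disconnections

**23 from 22.** The three O–benzyl bonds and the C3–Br bond are cut together. All four are hydrogenolysed on palladium, so the catechol and the chelated phenol appear only in the last flask, and the halogen left by the ring enlargement needs no step of its own. The forward step must spare the C2=C3 bond and the methyl ethers.

**22 from 18 and 19.** The C2–C3 and C3–C4 bonds are cut and C3 is taken out, which shrinks ring C to a furan. The hard six-membered ring with its C4–C4a bond becomes a five-membered ring plus a one-carbon reagent. The forward step must cyclopropanate the furan double bond in preference to everything else and must open the fused bond, through 20 and 21.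

**18 from 17.** The O–Si bond is cut. The ketone has to be presented as its enol derivative so that a C2=C3 double bond exists for the carbene. The forward step is an O-silylation that must exclude air, because 17 is prone to autoxidation at C2.

**17 from 15 (through 16).** The bond from ring A to the carbonyl carbon is cut. Ring A of 15 has a single unsubstituted carbon, ortho to two ether oxygens and para to a third, so an intramolecular acylation can only go there. The bicyclic ketone becomes an open-chain aryloxy acid. The acyl activation must be mild enough for four benzyl ethers and must not lead to loss of carbon monoxide.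

**15 from 14, and 14 from 9 and 13.** The ester is first taken back to its benzyl ester, then the ether bond between the ring A oxygen and the α-carbon is cut. This divides the molecule into two fragments of similar size, so the route is convergent. The forward step is an SN2 reaction of a phenoxide with a secondary, doubly activated bromide, and it must give O- and not C-alkylation.

**13 from 11 (through 12), and 11 from 10.** The C–Br bond and then the three benzyl–oxygen bonds are cut. One alkylation protects both phenols and the acid, and the ester then serves to acidify the α-position. The bromination must be ionic, since radical conditions would attack the benzylic CH2 groups.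

**9 from 6 (through 7 and 8), 6 from 5, 5 from 2 (through 3 and 4), 2 from 1.** Two aryl C–O bonds are traced back to C–Br bonds, and these to the C–H bonds of 1. The two oxygens are introduced one after the other with the benzylation in between, so the ring A oxygens destined for O1 and for the C5 hydroxyl are differentiated without a statistical monoprotection of a symmetric diol. The forward steps need clean mono-exchange on the symmetric dibromide 2 and a symmetric dibromination of 1.

## Other disconnections considered

**Alternative 1:** The cut is at the C6–O and C8–O bonds; the whole flavone skeleton is bought as luteolin A1.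
- Forward: the catechol of A1 is protected as the diphenylmethylene ketal, O7 is methylated and ring A is brominated twice to give A2. Heating A2 with NaOMe and CuBr in DMF–MeOH (copper-mediated Ullmann-type methoxylation) should replace both bromines and give A3; acid then removes the ketal.
- In favour: the skeleton is complete from the start, the sequence is about five steps, every reaction type is known on flavonoids, and the symmetric 6,8-pattern makes any base-induced opening and reclosure of the pyranone onto the other ortho oxygen degenerate.
- Against: two substitutions are needed at crowded carbons, each between two oxygen-bearing carbons, on a ring that the 5-phenoxide makes very electron-rich. Reductive loss of bromine would compete and give flavones lacking one methoxy group, which would be hard to separate from A3. The bromination must also spare C3 and ring B.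
- Comparison: Alternative 1 alters a finished ring A and relies on its symmetry, whereas the chosen plan fixes every oxygen before ring C exists. On precedent of the key step Alternative 1 is the better, and on step economy (five or six steps against twelve) it is clearly the better. The chosen plan is ahead only in the certainty of the substitution pattern and in the absence of close homologues at the end.

**Alternative 2:** The cut removes ring A altogether. Its four oxygenated carbons come from dimethyl squarate A4, and rings B and C come from the pyranone A5.
- Forward: a C6 organometallic derived from A5 adds to A4 to give the cyclobutenone A6. Heating A6 in xylene should open the four-membered ring to a dienylketene, which closes by a six-electron electrocyclization onto the neighbouring pyranone carbon (flavone C5–C4a) and tautomerizes to the hydroquinone A7. Methylation of the 8-hydroxyl and hydrogenolysis would finish the synthesis.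
- In favour: ring A is built with all four oxygens in place in one thermal step without reagents, and the route is convergent. The thermal rearrangement of 4-aryl- and 4-alkenyl-4-hydroxycyclobutenones is well established, so on precedent of the key step and on convergence Alternative 2 is the better. The two hydroxyl groups of A7 are distinguished by the hydrogen bond of the 5-hydroxyl to the carbonyl.
- Against: the metallated form of A5 is not a standard nucleophile, because 4-pyranones are themselves attacked and opened by organometallics, so the preparation of A6 is a second uncertain step. A7 is an electron-rich hydroquinone that should oxidize easily to the quinone, and an extra methylation is needed.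
- Comparison: step economy is about equal to, or slightly better than, the chosen plan (seven or eight steps). The chosen plan has only classical steps before its single uncertain one, whereas here the uncertainty is spread over two steps.

**Alternative 3:** The cut is at O1–C8a.
- Forward: the diketone A8 is oxidized at a carbon anode in hexafluoroisopropanol. The radical cation of ring A is attacked by the enol oxygen at the only C–H of that ring, and loss of a second electron and a proton should give A9. A boron trihalide would then remove the 5-methyl group (chelation control) and the benzyl groups.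
- In favour: ring A needs no differentiated protecting group, no halogen is carried, the oxidant is the electrode, and the sequence is about five steps. On step and atom economy Alternative 3 is the better.
- Against: A8 holds three electron-rich aryl ether units and an oxidizable enolized diketone, so nothing secures which is oxidized first. The C–H to be substituted is ortho to the deactivating acyl group, and over-oxidation or benzylic oxidation is possible. An anodic C–O closure of an enol oxygen onto a non-phenolic arene is as little precedented as the chosen key step, so on precedent the two are equal.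
- Comparison: the chosen plan rests on a ground-state polarity difference (one enol-ether double bond against benzene rings), which is easier to predict than a difference in oxidation potentials.

Key step: step 11

**Remarks on the chemistry**

- Compounds 13 to 17 have one stereocentre, are racemic and are written without descriptors. Compound 20 is a cis-fused racemate, of which one enantiomer is written. No stereocentre survives in 22 or 23.
- The atom mapping from 18 to 22 was checked: benzofuran C4, C5, C6, C7 become flavone C5, C6, C7, C8. No inconsistency was found in either structure.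
- It is assumed that 1 is brominated twice at the carbons ortho to the outer methoxy groups, as the directing effects predict.
- Three design choices are made: a benzyl ester in the ring B fragment, so that 10 is protected in one step; stepwise introduction of the two ring A oxygens; and acetate, not an amine, as the acid scavenger in step 12, since amines can retard O-debenzylation on palladium.

## Route

Step 1
Reactants: 1 1,2,3-trimethoxybenzene
Product: 2 1,5-dibromo-2,3,4-trimethoxybenzene
Conditions: NBS (2.05 equiv), MeCN, 0 °C → rt
Reagents that add atoms: N-bromosuccinimide, O=C1CCC(=O)N1Br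
Why: Electrophilic aromatic bromination; each outer methoxy group directs ortho and para to C4 and C6, whereas C5 is para only to the twisted central methoxy group, so two equivalents should give the symmetric dibromide.

Step 2
Reactants: 2 1,5-dibromo-2,3,4-trimethoxybenzene
Product: 5 5-bromo-2,3,4-trimethoxyphenol, via aryllithium 3 (not isolated), via dimethyl arylboronate 4 (not isolated)
Conditions: n-BuLi (1.0 equiv), THF, −78 °C; B(OMe)3, −78 → 0 °C; AcOH, 30% H2O2, 0 °C → rt
Reagents that add atoms: hydrogen peroxide, OO (phenol oxygen of 5); n-butyllithium, [Li]CCCC (lithium of 3); trimethyl borate, COB(OC)OC (boron and methoxy groups of 4)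
Why: Bromine–lithium exchange, borylation and oxidative migration from boron to oxygen (hydroxylation of an aryl halide through its boronate); the two bromines are equivalent and a second exchange on an aryllithium is much slower, so one equivalent should give mono-exchange.

Step 3
Reactants: 5 5-bromo-2,3,4-trimethoxyphenol
Product: 6 1-(benzyloxy)-5-bromo-2,3,4-trimethoxybenzene
Conditions: BnBr, K2CO3, DMF, rt
Reagents that add atoms: benzyl bromide, BrCc1ccccc1
Why: Williamson ether synthesis on a phenoxide; it marks this oxygen as the later C5 hydroxyl.

Step 4
Reactants: 6 1-(benzyloxy)-5-bromo-2,3,4-trimethoxybenzene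
Product: 9 5-(benzyloxy)-2,3,4-trimethoxyphenol, via aryllithium 7 (not isolated), via dimethyl arylboronate 8 (not isolated)
Conditions: n-BuLi (1.05 equiv), THF, −78 °C; B(OMe)3, −78 → 0 °C; AcOH, 30% H2O2, 0 °C; Na2S2O3 quench
Reagents that add atoms: hydrogen peroxide, OO (phenol oxygen of 9); n-butyllithium, [Li]CCCC (lithium of 7); trimethyl borate, COB(OC)OC (boron and methoxy groups of 8)
Why: The same exchange, borylation and oxidation sequence; at −78 °C the exchange is far faster than deprotonation of the benzylic ether, and the cold, buffered oxidation with a reductive quench protects the electron-rich phenol.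

Step 5
Reactants: 10 3,4-dihydroxyphenylacetic acid
Product: 11 benzyl [3,4-bis(benzyloxy)phenyl]acetate
Conditions: BnBr (3.3 equiv), K2CO3, DMF, 60 °C, N2
Reagents that add atoms: benzyl bromide, BrCc1ccccc1
Why: Williamson etherification of both phenols and O-alkylation of the carboxylate in one operation; the benzyl ester activates the α-position for the next step.

Step 6
Reactants: 11 benzyl [3,4-bis(benzyloxy)phenyl]acetate
Product: 13 benzyl bromo[3,4-bis(benzyloxy)phenyl]acetate (racemic), via lithium enolate 12 (not isolated)
Conditions: LiHMDS, THF, −78 °C; then added to NBS, THF, −78 °C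
Reagents that add atoms: N-bromosuccinimide, O=C1CCC(=O)N1Br; lithium hexamethyldisilazide, [Li]N([Si](C)(C)C)[Si](C)(C)C (lithium of 12)
Why: Electrophilic α-bromination of an ester enolate, with inverse addition to suppress coupling of the enolate with the product; ionic conditions avoid radical attack on the four benzylic CH2 groups, and the racemic stereocentre disappears at 18.

Step 7
Reactants: 9 5-(benzyloxy)-2,3,4-trimethoxyphenol; 13 benzyl bromo[3,4-bis(benzyloxy)phenyl]acetate
Product: 14 benzyl [5-(benzyloxy)-2,3,4-trimethoxyphenoxy][3,4-bis(benzyloxy)phenyl]acetate (racemic)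
Conditions: K2CO3, acetone, rt
Reagents that add atoms: none
Why: SN2 displacement (Williamson) of a secondary bromide activated by both the ester and the aryl group; a polar aprotic medium should favour O- over C-alkylation of the phenoxide.

Step 8
Reactants: 14 benzyl [5-(benzyloxy)-2,3,4-trimethoxyphenoxy][3,4-bis(benzyloxy)phenyl]acetate
Product: 15 [5-(benzyloxy)-2,3,4-trimethoxyphenoxy][3,4-bis(benzyloxy)phenyl]acetic acid (racemic)
Conditions: LiOH, THF–MeOH–H2O, rt; then 1 M HCl to pH 3
Reagents that add atoms: lithium hydroxide, [Li+].[OH-] (one carboxyl oxygen)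
Why: Saponification of the benzyl ester by acyl–oxygen cleavage; aryl benzyl and methyl ethers are inert to hydroxide.

Step 9
Reactants: 15 [5-(benzyloxy)-2,3,4-trimethoxyphenoxy][3,4-bis(benzyloxy)phenyl]acetic acid
Product: 17 4-(benzyloxy)-2-[3,4-bis(benzyloxy)phenyl]-5,6,7-trimethoxy-1-benzofuran-3(2H)-one (racemic), via mixed trifluoroacetic anhydride 16 (not isolated)
Conditions: TFAA (1.5 equiv), CH2Cl2, 0 °C → rt, Ar; degassed pH 7 buffer
Reagents that add atoms: trifluoroacetic anhydride, O=C(OC(=O)C(F)(F)F)C(F)(F)F (trifluoroacetyl group of 16 only)
Why: Intramolecular Friedel–Crafts acylation through the mixed anhydride; the only free carbon of ring A is ortho to two ether oxygens and para to a third, so the five-membered ketone should close without a strong Lewis acid and the benzyl ethers should survive.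

Step 10
Reactants: 17 4-(benzyloxy)-2-[3,4-bis(benzyloxy)phenyl]-5,6,7-trimethoxy-1-benzofuran-3(2H)-one
Product: 18 {[4-(benzyloxy)-2-[3,4-bis(benzyloxy)phenyl]-5,6,7-trimethoxy-1-benzofuran-3-yl]oxy}(tert-butyl)dimethylsilane
Conditions: TBSOTf, Et3N, CH2Cl2, 0 °C, Ar
Reagents that add atoms: tert-butyldimethylsilyl triflate, CC(C)(C)[Si](C)(C)OS(=O)(=O)C(F)(F)F
Why: O-silylation of an enolizable ketone to its silyl enol ether; the enol form is an aromatic benzofuran, which favours O-silylation and removes the oxidation-prone C2–H.

Step 11
Reactants: 18 {[4-(benzyloxy)-2-[3,4-bis(benzyloxy)phenyl]-5,6,7-trimethoxy-1-benzofuran-3-yl]oxy}(tert-butyl)dimethylsilane; 19 bromoform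
Product: 22 5-(benzyloxy)-2-[3,4-bis(benzyloxy)phenyl]-3-bromo-6,7,8-trimethoxy-4H-chromen-4-one, via dibromocyclopropane 20 (not isolated), via siloxyflavylium bromide 21 (not isolated)
Conditions: CHBr3 (3 equiv), KOtBu (4 equiv), toluene, −20 °C → rt
Reagents that add atoms: none
Why: Proposed new method: tert-butoxide removes HBr from 19 to give dibromocarbene, which should add as an electrophile in a concerted [2+1] cycloaddition to the C2=C3 bond of 18 to give the cis-fused cyclopropane 20; disrotatory electrocyclic opening of 20, with departure of the bromide lying over the five-membered ring, cleaves the old C2–C3 bond and gives the aromatic 4-siloxyflavylium ion 21, which loses its silyl group to bromide or tert-butoxide and leaves the C4 carbonyl of 22. The closest known reaction types are the dihalocarbene ring enlargement of cyclic silyl enol ethers to 2-halo-2-enones and the Ciamician–Dennstedt enlargement of indoles to 3-haloquinolines; neither has been shown on a 3-siloxybenzofuran. Ring C is not closed by a cyclization: the three-membered ring is closed by the cheletropic addition and the six-membered ring then arises by electrocyclic ring enlargement, so the new carbon C3 ends up bonded to C2 and to C4. No stereocentre remains, since the two stereogenic carbons of 20 are necessarily cis and become sp2 again in 21. The step needs chemoselectivity for the furan double bond over three alkoxy-substituted benzene rings and four benzylic CH2 groups, which the two oxygen donors on C2=C3 (O1 and the siloxy oxygen) should secure towards an electrophilic carbene. It also needs cleavage of the fused bond and not of a bond to the CBr2 carbon, which follows because only that opening is the allowed cyclopropyl-to-allyl cation process and only it gives a cation stabilized by O1 and by the siloxy oxygen. The tert-butyldimethylsilyl group is kept because it should resist attack of tert-butoxide at silicon long enough for the carbene to add, whereas a free enolate would be alkylated at C2.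

Step 12
Reactants: 22 5-(benzyloxy)-2-[3,4-bis(benzyloxy)phenyl]-3-bromo-6,7,8-trimethoxy-4H-chromen-4-one
Product: 23 sideritiflavone, 2-(3,4-dihydroxyphenyl)-5-hydroxy-6,7,8-trimethoxy-4H-chromen-4-one
Conditions: H2 (1 atm), 10% Pd/C, NaOAc, THF–MeOH, rt
Reagents that add atoms: none
Why: Catalytic hydrogenolysis of three aryl benzyl ethers and hydrodehalogenation of the vinylic C–Br bond in one operation; acetate takes up the HBr, and the flavone C2=C3 bond is normally inert at one atmosphere of hydrogen.

## Compound list

1 | 1,2,3-trimethoxybenzene | COc1cccc(OC)c1OC | starting material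
2 | 1,5-dibromo-2,3,4-trimethoxybenzene | COc1c(Br)cc(Br)c(OC)c1OC | intermediate
3 | (5-bromo-2,3,4-trimethoxyphenyl)lithium | [Li]c1cc(Br)c(OC)c(OC)c1OC | intermediate (not isolated)
4 | dimethyl (5-bromo-2,3,4-trimethoxyphenyl)boronate | COB(OC)c1cc(Br)c(OC)c(OC)c1OC | intermediate (not isolated)
5 | 5-bromo-2,3,4-trimethoxyphenol | COc1c(O)cc(Br)c(OC)c1OC | intermediate
6 | 1-(benzyloxy)-5-bromo-2,3,4-trimethoxybenzene | COc1c(OCc2ccccc2)cc(Br)c(OC)c1OC | intermediate
7 | [5-(benzyloxy)-2,3,4-trimethoxyphenyl]lithium | [Li]c1cc(OCc2ccccc2)c(OC)c(OC)c1OC | intermediate (not isolated)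
8 | dimethyl [5-(benzyloxy)-2,3,4-trimethoxyphenyl]boronate | COB(OC)c1cc(OCc2ccccc2)c(OC)c(OC)c1OC | intermediate (not isolated)
9 | 5-(benzyloxy)-2,3,4-trimethoxyphenol | COc1c(O)cc(OCc2ccccc2)c(OC)c1OC | intermediate
10 | 3,4-dihydroxyphenylacetic acid | OC(=O)Cc1ccc(O)c(O)c1 | starting material
11 | benzyl [3,4-bis(benzyloxy)phenyl]acetate | O=C(Cc1ccc(OCc2ccccc2)c(OCc2ccccc2)c1)OCc1ccccc1 | intermediate
12 | lithium enolate of 11 (double-bond geometry not defined) | [Li]OC(OCc1ccccc1)=Cc1ccc(OCc2ccccc2)c(OCc2ccccc2)c1 | intermediate (not isolated)
13 | benzyl bromo[3,4-bis(benzyloxy)phenyl]acetate (racemic) | O=C(OCc1ccccc1)C(Br)c1ccc(OCc2ccccc2)c(OCc2ccccc2)c1 | intermediate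
14 | benzyl [5-(benzyloxy)-2,3,4-trimethoxyphenoxy][3,4-bis(benzyloxy)phenyl]acetate (racemic) | COc1c(OC(C(=O)OCc2ccccc2)c2ccc(OCc3ccccc3)c(OCc3ccccc3)c2)cc(OCc2ccccc2)c(OC)c1OC | intermediate
15 | [5-(benzyloxy)-2,3,4-trimethoxyphenoxy][3,4-bis(benzyloxy)phenyl]acetic acid (racemic) | COc1c(OC(C(=O)O)c2ccc(OCc3ccccc3)c(OCc3ccccc3)c2)cc(OCc2ccccc2)c(OC)c1OC | intermediate
16 | mixed anhydride of 15 with trifluoroacetic acid (racemic) | COc1c(OC(C(=O)OC(=O)C(F)(F)F)c2ccc(OCc3ccccc3)c(OCc3ccccc3)c2)cc(OCc2ccccc2)c(OC)c1OC | intermediate (not isolated)
17 | 4-(benzyloxy)-2-[3,4-bis(benzyloxy)phenyl]-5,6,7-trimethoxy-1-benzofuran-3(2H)-one (racemic) | COc1c(OC)c(OCc2ccccc2)c2c(c1OC)OC(c1ccc(OCc3ccccc3)c(OCc3ccccc3)c1)C2=O | intermediate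
18 | {[4-(benzyloxy)-2-[3,4-bis(benzyloxy)phenyl]-5,6,7-trimethoxy-1-benzofuran-3-yl]oxy}(tert-butyl)dimethylsilane | COc1c(OC)c(OCc2ccccc2)c2c(O[Si](C)(C)C(C)(C)C)c(-c3ccc(OCc4ccccc4)c(OCc4ccccc4)c3)oc2c1OC | intermediate
19 | bromoform | BrC(Br)Br | starting material
20 | 6-(benzyloxy)-1a-[3,4-bis(benzyloxy)phenyl]-1,1-dibromo-6b-[(tert-butyldimethylsilyl)oxy]-3,4,5-trimethoxy-1a,6b-dihydro-1H-cyclopropa[b][1]benzofuran (racemic, cis ring fusion, one enantiomer written) | COc1c(OC)c(OCc2ccccc2)c2c(c1OC)O[C@@]1(c3ccc(OCc4ccccc4)c(OCc4ccccc4)c3)C(Br)(Br)[C@@]21O[Si](C)(C)C(C)(C)C | intermediate (not isolated)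
21 | 5-(benzyloxy)-2-[3,4-bis(benzyloxy)phenyl]-3-bromo-4-[(tert-butyldimethylsilyl)oxy]-6,7,8-trimethoxychromenylium bromide | COc1c(OC)c(OCc2ccccc2)c2c(O[Si](C)(C)C(C)(C)C)c(Br)c(-c3ccc(OCc4ccccc4)c(OCc4ccccc4)c3)[o+]c2c1OC.[Br-] | intermediate (not isolated)
22 | 5-(benzyloxy)-2-[3,4-bis(benzyloxy)phenyl]-3-bromo-6,7,8-trimethoxy-4H-chromen-4-one | COc1c(OC)c(OCc2ccccc2)c2c(=O)c(Br)c(-c3ccc(OCc4ccccc4)c(OCc4ccccc4)c3)oc2c1OC | intermediate
23 | sideritiflavone, 2-(3,4-dihydroxyphenyl)-5-hydroxy-6,7,8-trimethoxy-4H-chromen-4-one | COc1c(OC)c(O)c2c(=O)cc(-c3ccc(O)c(O)c3)oc2c1OC | target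

## Step count and least certain steps

Total step count: 12. Longest linear sequence: 10 steps (steps 1 to 4 and 7 to 12, from 1); the branch from 10 (steps 5 and 6) joins at step 7.

**Step 11 (key step).**
- What may go wrong:
  - (a) Slow carbene addition to a tetrasubstituted, shielded and partly aromatic double bond, so that the carbene is consumed by tert-butoxide.
  - (b) Desilylation of 18 by tert-butoxide before the cycloaddition, followed by alkylation of the enolate at C2.
  - (c) Arrest at the cyclopropane stage, or attack of excess alkoxide at C2 of the product with ring contraction.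
- Fallback (known chemistry), from 9 back to the route at 23. Houben–Hoesch acylation of 9 with acetonitrile (HCl, ZnCl2, Et2O, 0 °C; then aqueous hydrolysis) at the only free ring carbon should give 1-[6-(benzyloxy)-2-hydroxy-3,4,5-trimethoxyphenyl]ethan-1-one F1. Claisen–Schmidt condensation of F1 with purchased 3,4-bis(benzyloxy)benzaldehyde F2 (KOH, EtOH) should give the chalcone (E)-1-[6-(benzyloxy)-2-hydroxy-3,4,5-trimethoxyphenyl]-3-[3,4-bis(benzyloxy)phenyl]prop-2-en-1-one F3. Oxidative cyclization with catalytic iodine in DMSO at 120 °C should give 5-(benzyloxy)-2-[3,4-bis(benzyloxy)phenyl]-6,7,8-trimethoxy-4H-chromen-4-one F4. Hydrogenolysis over Pd/C as in step 12 would then give 23.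

**Step 9.**
- What may go wrong: loss of carbon monoxide from the activated acyl species, because the resulting cation is stabilized by the ether oxygen and by ring B; acid-induced loss of the benzyl ether peri to the new carbonyl; or autoxidation of the product at C2 during work-up.
- Fallback, from 9 back to the route at 17, with the bond order reversed (carbon–carbon bond first, ring oxygen bond second). Houben–Hoesch acylation of 9 with purchased [3,4-bis(benzyloxy)phenyl]acetonitrile F5 (HCl, ZnCl2, Et2O, 0 °C; then H2O, 60 °C) should give 1-[6-(benzyloxy)-2-hydroxy-3,4,5-trimethoxyphenyl]-2-[3,4-bis(benzyloxy)phenyl]ethan-1-one F6, whose acyl group has no α-oxygen and cannot lose carbon monoxide. α-Bromination with phenyltrimethylammonium tribromide (THF, 0 °C) should give 1-[6-(benzyloxy)-2-hydroxy-3,4,5-trimethoxyphenyl]-2-bromo-2-[3,4-bis(benzyloxy)phenyl]ethan-1-one F7. Intramolecular Williamson closure (K2CO3, acetone) should then give 17.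

**Step 6.**
- What may go wrong: coupling of the enolate with the bromo ester already formed, double bromination, or solvolysis of the labile benzylic bromide on isolation.
- Fallback, from 11 back to the route at 14 (it replaces steps 6 and 7). Diazo transfer to 11 with 4-acetamidobenzenesulfonyl azide and DBU in MeCN should give benzyl [3,4-bis(benzyloxy)phenyl](diazo)acetate F8. Rh2(OAc)4-catalysed O–H insertion of the derived carbenoid into 9 (CH2Cl2, rt) should give 14.

**Step 12.**
- What may go wrong: incomplete debenzylation through poisoning of the catalyst by bromide, over-reduction of the C2=C3 bond during the long exposure needed for three ethers, or oxidation of the catechol on work-up.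
- Fallback, from 22 back to the route at 23, without hydrogen. Debenzylation with BCl3 and pentamethylbenzene (CH2Cl2, −78 °C) should give 3-bromo-2-(3,4-dihydroxyphenyl)-5-hydroxy-6,7,8-trimethoxy-4H-chromen-4-one F9. Reductive removal of the α-bromine of the enone with zinc dust in AcOH at rt should give 23.

## Further compounds

F1 | step 11 | 1-[6-(benzyloxy)-2-hydroxy-3,4,5-trimethoxyphenyl]ethan-1-one | COc1c(O)c(C(C)=O)c(OCc2ccccc2)c(OC)c1OC
F2 | step 11 | 3,4-bis(benzyloxy)benzaldehyde (purchased, not made) | O=Cc1ccc(OCc2ccccc2)c(OCc2ccccc2)c1
F3 | step 11 | (E)-1-[6-(benzyloxy)-2-hydroxy-3,4,5-trimethoxyphenyl]-3-[3,4-bis(benzyloxy)phenyl]prop-2-en-1-one | COc1c(O)c(C(=O)/C=C/c2ccc(OCc3ccccc3)c(OCc3ccccc3)c2)c(OCc2ccccc2)c(OC)c1OC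
F4 | step 11 | 5-(benzyloxy)-2-[3,4-bis(benzyloxy)phenyl]-6,7,8-trimethoxy-4H-chromen-4-one | COc1c(OC)c(OCc2ccccc2)c2c(=O)cc(-c3ccc(OCc4ccccc4)c(OCc4ccccc4)c3)oc2c1OC
F5 | step 9 | [3,4-bis(benzyloxy)phenyl]acetonitrile (purchased, not made) | N#CCc1ccc(OCc2ccccc2)c(OCc2ccccc2)c1
F6 | step 9 | 1-[6-(benzyloxy)-2-hydroxy-3,4,5-trimethoxyphenyl]-2-[3,4-bis(benzyloxy)phenyl]ethan-1-one | COc1c(O)c(C(=O)Cc2ccc(OCc3ccccc3)c(OCc3ccccc3)c2)c(OCc2ccccc2)c(OC)c1OC
F7 | step 9 | 1-[6-(benzyloxy)-2-hydroxy-3,4,5-trimethoxyphenyl]-2-bromo-2-[3,4-bis(benzyloxy)phenyl]ethan-1-one (racemic) | COc1c(O)c(C(=O)C(Br)c2ccc(OCc3ccccc3)c(OCc3ccccc3)c2)c(OCc2ccccc2)c(OC)c1OC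
F8 | step 6 | benzyl [3,4-bis(benzyloxy)phenyl](diazo)acetate | [N-]=[N+]=C(C(=O)OCc1ccccc1)c1ccc(OCc2ccccc2)c(OCc2ccccc2)c1
F9 | step 12 | 3-bromo-2-(3,4-dihydroxyphenyl)-5-hydroxy-6,7,8-trimethoxy-4H-chromen-4-one | COc1c(OC)c(O)c2c(=O)c(Br)c(-c3ccc(O)c(O)c3)oc2c1OC
A1 | alternative 1 | luteolin | O=c1cc(-c2ccc(O)c(O)c2)oc2cc(O)cc(O)c12
A2 | alternative 1 | 6,8-dibromo-2-(2,2-diphenyl-1,3-benzodioxol-5-yl)-5-hydroxy-7-methoxy-4H-chromen-4-one | COc1c(Br)c(O)c2c(=O)cc(-c3ccc4OC(c5ccccc5)(c5ccccc5)Oc4c3)oc2c1Br
A3 | alternative 1 | 2-(2,2-diphenyl-1,3-benzodioxol-5-yl)-5-hydroxy-6,7,8-trimethoxy-4H-chromen-4-one | COc1c(OC)c(O)c2c(=O)cc(-c3ccc4OC(c5ccccc5)(c5ccccc5)Oc4c3)oc2c1OC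
A4 | alternative 2 | dimethyl squarate, 3,4-dimethoxycyclobut-3-ene-1,2-dione | COC1=C(OC)C(=O)C1=O
A5 | alternative 2 | 2-[3,4-bis(benzyloxy)phenyl]-4H-pyran-4-one | O=c1ccoc(-c2ccc(OCc3ccccc3)c(OCc3ccccc3)c2)c1
A6 | alternative 2 | 4-{6-[3,4-bis(benzyloxy)phenyl]-4-oxo-4H-pyran-2-yl}-4-hydroxy-2,3-dimethoxycyclobut-2-en-1-one (racemic) | COC1=C(OC)C(O)(c2cc(=O)cc(-c3ccc(OCc4ccccc4)c(OCc4ccccc4)c3)o2)C1=O
A7 | alternative 2 | 2-[3,4-bis(benzyloxy)phenyl]-5,8-dihydroxy-6,7-dimethoxy-4H-chromen-4-one | COc1c(OC)c(O)c2c(=O)cc(-c3ccc(OCc4ccccc4)c(OCc4ccccc4)c3)oc2c1O
A8 | alternative 3 | 1-[3,4-bis(benzyloxy)phenyl]-3-(2,3,4,5-tetramethoxyphenyl)propane-1,3-dione | COc1cc(C(=O)CC(=O)c2ccc(OCc3ccccc3)c(OCc3ccccc3)c2)c(OC)c(OC)c1OC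
A9 | alternative 3 | 2-[3,4-bis(benzyloxy)phenyl]-5,6,7,8-tetramethoxy-4H-chromen-4-one | COc1c(OC)c(OC)c2c(=O)cc(-c3ccc(OCc4ccccc4)c(OCc4ccccc4)c3)oc2c1OC
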